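(The data were computed on assumed constants, noise included.)

0.186 is the number to carry from the ash run: at 15.0 h L holds 7.6% of the Z charged and X holds 40.8%. Call this L gained per X gained the L-per-X ratio, a selectivity factor.

| setting | ash | elm | maple | alder | Wednesday's | Tuesday's | Monday's | Friday's |
|---|---|---|---|---|---|---|---|---|
| Z | 0.020 M | 0.013 M | 0.030 M | 0.020 M | 0.020 M (fed, over 12 h) | 0.020 M | 0.020 M | 0.020 M |
| E | 2.5 equiv | 2.5 equiv | 2.5 equiv | 5 equiv | 2.50 equiv | 2.50 equiv (in portions, 4, over 12 h) | 2.50 equiv (fed, over 12 h) | 2.50 equiv |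
| Q | 1.2 equiv | 1.2 equiv | 1.2 equiv | 1.2 equiv | 1.20 equiv | 1.20 equiv | 1.20 equiv | 1.20 equiv |
| remark | run made earlier | run made earlier | run made earlier | run made earlier | all else is in the flask from the start; the feed brings no volume worth counting | first portion at the start, last at 12 h | all else is in the flask from the start; the feed brings no volume worth counting | everything together at the start |
| time |  |  |  |  | 15 h | 15 h | 15 h | 15 h |

| run | time / h | X / % | L / % |
|---|---|---|---|
| ash | 1.33 | 5.7 | 1.3 |
| ash | 4.00 | 16.0 | 2.6 |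
| ash | 8.00 | 27.4 | 4.6 |
| ash | 10.0 | 32.3 | 6.0 |
| ash | 15.0 | 40.8 | 7.6 |
| elm | 1.33 | 3.9 | 0.5 |
| elm | 2.50 | 7.9 | 0.7 |
| elm | 5.00 | 14.2 | 2.7 |
| elm | 10.0 | 22.6 | 4.2 |
| elm | 20.0 | 37.6 | 8.0 |
| maple | 1.33 | 10.1 | 1.1 |
| maple | 2.50 | 15.0 | 2.9 |
| maple | 5.00 | 26.9 | 4.1 |
| maple | 10.0 | 41.9 | 7.0 |
| maple | 20.0 | 56.8 | 10.6 |
| alder | 1.50 | 7.7 | 1.2 |
| alder | 5.00 | 22.1 | 2.2 |
| alder | 8.00 | 30.4 | 2.2 |
| alder | 12.0 | 39.0 | 3.4 |
| alder | 20.0 | 52.2 | 5.5 |

(readings scatter by 0.5 percentage points)

- percentages count the Z that a species holds: one L counts as two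
- what may be going on: Z + E <-> D + G; Q + G -> X; Z + G -> L; E <-> J

1. the best flask by share of X in X plus L; "all alike" if 1.5 percentage points covers them all (Wednesday's / Tuesday's / Monday's / Friday's / all alike)
2. share of X in X plus L at the end, Wednesday's
3. share of X in X plus L at the end, Tuesday's
4. share of X in X plus L at the end, Monday's
5. share of X in X plus L at the end, Friday's

Divide the rate of L by the rate of X. G stands in both and cancels, and time drops out, so the ratio follows free Z over Q, each as a fraction of its charge. So dilution at fixed equivalents should leave it alone, and the last readings of the elm and maple runs give 0.213 and 0.187. But the alder run, with 5 equiv of E, gives 0.105, less than the ash run, which reads as less free Z.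

X over X plus L then follows from the ratio. Friday's flask repeats the ash run, so I reckon 84.3% for it. Monday's and Tuesday's flasks get their E over 12 h, so I expect a lower share there than in Friday's flask, and a higher one in Wednesday's flask, where Z is fed into E over the same time.

The forecast picks Wednesday's, with 90% for Wednesday's, 80% for Tuesday's, 78.5% for Monday's and 84.5% for Friday's. Its ground for Wednesday's is that “free Z stays low in excess base”.

The flasks give 88.9% for Wednesday's, the largest share, against 76.3% for Tuesday's, 76.8% for Monday's and 84.1% for Friday's. The forecast's pick and its shares stand within tolerance.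

    Z + E ⇌ D + G, settled at all times (K = 2.26)
    Q + G → X (k = 7.14 × 10⁻⁴ M⁻¹ s⁻¹)
    Z + G → L (k = 3.70 × 10⁻⁴ M⁻¹ s⁻¹)
    E ⇌ J (K = 0.740, k = 6.31 × 10⁻⁵ s⁻¹)

Now leave Tuesday's flask until 25.0 h, with nothing else changed. At 15.0 h it holds 34.5% of X and 10.7% of L, and at the later time X stands at 48.1%. Charge the X gained in between with the ash ratio 0.186. L then comes to 13.2%, and X over X plus L to 78.5%. Tuesday's flask left that long holds 13.0% of L, and its share is 78.8%.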